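**Retrosynthetic overview**
- The central 1,4-dioxane is cut into two identical 6α,7α-epoxides of 12-methoxyabieta-8,11,13-triene. Each C7–O bond forms with inversion and each C6–O bond is kept; the epoxide comes from ferruginol methyl ether by dehydrogenation and α-face epoxidation.
- Ring A is cut at C10–C1 and C2–C3. A two-carbon vinylphosphonium unit (C1–C2) joins the ring-fusion carbon C10 to the aldehyde carbon C3 of a bicyclic (rings B and C) methylene aldehyde, and the ring closes at C2–C3 by Wittig olefination.
- Enabling feature: C10 is the quaternary benzylic carbon between rings A and B, bonded to C9 of aromatic ring C. It can therefore be generated as a tertiary benzylic radical from an exocyclic C10=C20 alkene (the added hydrogen becomes the C20 methyl). C3 sits on the gem-dimethyl carbon C4 as a non-enolisable aldehyde.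
- One catalytic stereo-event (asymmetric epoxidation of an allylic alcohol) is relayed by SN2 opening to C5. The temporary oxygenated C10 is then planarised, and C5 controls C10 (key step) and later C6 and C7.
- Ring order: C and B (bought tetralone), then A (step 9), then the oxirane (step 12), then the 1,4-dioxane (step 13).

Key step: step 9

Remark: abietane numbering (C1–C20, rings A, B, C) is used for all intermediates; the target is read as the C2-symmetric dimer with 5α-H, 10β-methyl, 6α-O and 7β-O in each half.

**Route**

Step 1
Reactants: 1 7-methoxy-1-tetralone; 2 propan-2-ol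
Product: 3 7-methoxy-6-(propan-2-yl)-3,4-dihydronaphthalen-1(2H)-one
Conditions: polyphosphoric acid, 75 °C
Reagents that add atoms: none
Why: Friedel–Crafts alkylation; the isopropyl cation should attack the position ortho to the methoxy group that is not peri to the carbonyl.

Step 2
Reactants: 3
Product: 4 7-methoxy-6-(propan-2-yl)-3,4-dihydronaphthalen-1-yl trifluoromethanesulfonate
Conditions: Tf2O, 2,6-di-tert-butyl-4-methylpyridine, CH2Cl2, 0 → 23 °C
Reagents that add atoms: trifluoromethanesulfonic anhydride, O=S(=O)(OS(=O)(=O)C(F)(F)F)C(F)(F)F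
Why: enol triflate formation by O-sulfonylation of the only possible enol of the tetralone under a non-nucleophilic base.

Step 3
Reactants: 4; 5 (tributylstannyl)methanol
Product: 6 [7-methoxy-6-(propan-2-yl)-3,4-dihydronaphthalen-1-yl]methanol
Conditions: Pd(PPh3)4 (5 mol%), LiCl, 1,4-dioxane, 100 °C
Reagents that add atoms: none
Why: Stille coupling of the alkenyl triflate with the hydroxymethyl stannane installs C20 as the allylic alcohol needed for a directed epoxidation.

Step 4
Reactants: 6
Product: 7 [(1S,2S)-1,2-epoxy-7-methoxy-6-(propan-2-yl)-1,2,3,4-tetrahydronaphthalen-1-yl]methanol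
Conditions: Ti(OiPr)4 (10 mol%), L-(+)-diethyl tartrate (12 mol%), t-BuOOH, 4 Å MS, CH2Cl2, −25 °C
Reagents that add atoms: tert-butyl hydroperoxide, CC(C)(C)OO
Why: Sharpless asymmetric epoxidation; the titanium tartrate complex should deliver oxygen to one face of the trisubstituted allylic alcohol (L-(+)-tartrate gives the (1S,2S)-epoxide by the usual mnemonic), which puts the oxygen at the future C5 on the α face.

Step 5
Reactants: 7; 8 2-methylpropanenitrile
Product: 9 2-[(1S,2S)-1-hydroxy-1-(hydroxymethyl)-7-methoxy-6-(propan-2-yl)-1,2,3,4-tetrahydronaphthalen-2-yl]-2-methylpropanenitrile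
Conditions: 8 (3 equiv), LiN(iPr)2 (LDA, 3 equiv), THF, −78 °C; add 7; −78 → 45 °C; cold H2O quench
Reagents that add atoms: none
Why: SN2 opening of the epoxide by the lithiated nitrile at the secondary carbon (future C5), anti to the oxygen, should transfer the catalyst-set configuration into the C4–C5 bond with inversion and install the gem-dimethyl carbon C4 with C3 as a nitrile.

Step 6
Reactants: 9
Product: 10 cyclic thionocarbonate of 9 (thiocarbonyl bridge over the tertiary and the primary oxygen)
Conditions: 1,1'-thiocarbonyldiimidazole, DMAP (cat.), toluene, 80 °C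
Reagents that add atoms: 1,1'-thiocarbonyldiimidazole, S=C(n1ccnc1)n1ccnc1
Why: thiocarbonylation of the 1,2-diol, the first stage of a Corey–Winter olefination; no stereocentre is touched.

Step 7
Reactants: 10
Product: 11 2-[(2R)-7-methoxy-1-methylidene-6-(propan-2-yl)-1,2,3,4-tetrahydronaphthalen-2-yl]-2-methylpropanenitrile
Conditions: 1,3-dimethyl-2-phenyl-1,3,2-diazaphospholidine (3 equiv), THF, 40 °C
Reagents that add atoms: none
Why: Corey–Winter olefination; desulfurisation to the cyclic carbene and loss of CO2 should turn the temporary diol carbon into the exocyclic C10=C20 methylene without a benzylic cation, so C5 is not scrambled.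

Step 8
Reactants: 11
Product: 13 2-[(2R)-7-methoxy-1-methylidene-6-(propan-2-yl)-1,2,3,4-tetrahydronaphthalen-2-yl]-2-methylpropanal, via N-aluminated aldimine 12 (not isolated)
Conditions: iBu2AlH, toluene, −78 °C; aq. potassium sodium tartrate, then aq. tartaric acid (pH 3–4), 0 °C
Reagents that add atoms: diisobutylaluminium hydride, CC(C)C[AlH]CC(C)C (in 12 only); water, O
Why: partial reduction of the hindered nitrile with DIBAL-H should stop at the aluminated aldimine, whose mild hydrolysis gives the non-enolisable aldehyde while the acid-sensitive exocyclic styrene is kept.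

Step 9
Reactants: 13; 14 triphenyl(vinyl)phosphonium bromide
Product: 17 (5S,10S)-12-methoxyabieta-2,8,11,13-tetraene, via phosphonium bromide 15 (not isolated), via phosphorus ylide 16 (not isolated)
Conditions: 14 (2 equiv), Fe(acac)3 (0.3 equiv), PhSiH3 (2.5 equiv, slow addition), i-PrOH/THF 1:1, 40 °C; then evaporate, THF, KOtBu (3 equiv), 0 → 23 °C
Reagents that add atoms: none
Why: Proposed new method: an iron hydride formed from Fe(acac)3 and PhSiH3 should transfer a hydrogen atom to the terminal C20 of the styrenyl alkene of 13, which creates the C20 methyl and a tertiary benzylic C10 radical; this radical adds to the terminal carbon of the electrophilic vinylphosphonium 14 (C10–C1 bond), the α-phosphonio radical is reduced by divalent iron and protonated to salt 15, and KOtBu then gives ylide 16, whose intramolecular Wittig reaction with the C3 aldehyde forms the C2=C3 bond. The closest known reaction types are the metal-hydride hydrogen-atom-transfer radical conjugate addition/aldol annulations of alkenyl aldehydes, radical additions to vinylphosphonium salts that end in ylides, and the anionic vinylphosphonium (Schweizer-type) annulation. Ring A closes as a six-membered ring by Wittig olefination, with C2 attacking the exocyclic C3 carbonyl, so there is no competing ring size. The new C10 stereocentre is controlled by C5: the bulky CMe2CHO group shields its own face of the planar benzylic radical, so C1 should enter anti to it (α) and the methyl ends up β, the arrangement that closes to the trans-fused decalin. The step needs hydrogen-atom transfer to the electron-rich styrene and not to the electron-poor vinylphosphonium or the hindered aldehyde, which the polarity of the hydride donor should secure. It also needs capture of the benzylic radical before it is reduced or hands a hydrogen atom back from C5, which the excess of 14 and the slow silane addition are meant to secure.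

Step 10
Reactants: 17
Product: 18 (5S,10S)-12-methoxyabieta-8,11,13-triene (ferruginol methyl ether)
Conditions: H2 (1 atm), 10% Pd/C, EtOAc, 23 °C
Reagents that add atoms: none
Why: heterogeneous catalytic hydrogenation of the isolated cis-disubstituted C2=C3 alkene; the arene is untouched and no stereocentre is formed.

Step 11
Reactants: 18
Product: 19 (5S,10S)-12-methoxyabieta-6,8,11,13-tetraene
Conditions: DDQ (1.1 equiv), 1,4-dioxane, 23 → 60 °C
Reagents that add atoms: none
Why: DDQ dehydrogenation; hydride abstraction from C7–H, which is benzylic and para to the methoxy group, followed by loss of H6 should give the styrene, and the quaternary C10 rules out aromatisation of ring B.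

Step 12
Reactants: 19
Product: 20 (5S,10S)-6α,7α-epoxy-12-methoxyabieta-8,11,13-triene
Conditions: dimethyldioxirane (acetone solution), CH2Cl2, −40 → 0 °C; used crude
Reagents that add atoms: dimethyldioxirane, CC1(C)OO1
Why: epoxidation with a neutral dioxirane from the α face, opposite to the axial C10 methyl and the 4β-methyl, should set C6 and the provisional C7 configuration without acid that would open the p-methoxybenzylic epoxide.

Step 13
Reactants: 20 (two molecules)
Product: 21 CNP0327150.1
Conditions: BF3·OEt2 (5 mol%), 4 Å MS, CH2Cl2 (1 M in 20), −78 → −40 °C; Et3N quench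
Reagents that add atoms: none
Why: Lewis-acid-catalysed head-to-tail dimerisation of an aryl epoxide to a 1,4-dioxane; the oxirane oxygen of one molecule should attack the activated benzylic C7 of the other from the β face (inversion) and the freed C6 alkoxide closes the ring on the second C7 in the same way, so both C6–O bonds stay α and both C7–O bonds become β (all-equatorial, trans-fused).

**Compound list**
1 | 7-methoxy-1-tetralone | COc1ccc2c(c1)C(=O)CCC2 | starting material
2 | propan-2-ol | CC(C)O | starting material
3 | 7-methoxy-6-(propan-2-yl)-3,4-dihydronaphthalen-1(2H)-one | COc1cc2c(cc1C(C)C)CCCC2=O | intermediate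
4 | 7-methoxy-6-(propan-2-yl)-3,4-dihydronaphthalen-1-yl trifluoromethanesulfonate | COc1cc2c(cc1C(C)C)CCC=C2OS(=O)(=O)C(F)(F)F | intermediate
5 | (tributylstannyl)methanol | CCCC[Sn](CCCC)(CCCC)CO | starting material
6 | [7-methoxy-6-(propan-2-yl)-3,4-dihydronaphthalen-1-yl]methanol | COc1cc2c(cc1C(C)C)CCC=C2CO | intermediate
7 | [(1S,2S)-1,2-epoxy-7-methoxy-6-(propan-2-yl)-1,2,3,4-tetrahydronaphthalen-1-yl]methanol | COc1cc2c(cc1C(C)C)CC[C@@H]1O[C@]21CO | intermediate
8 | 2-methylpropanenitrile | CC(C)C#N | starting material
9 | 2-[(1S,2S)-1-hydroxy-1-(hydroxymethyl)-7-methoxy-6-(propan-2-yl)-1,2,3,4-tetrahydronaphthalen-2-yl]-2-methylpropanenitrile (tertiary OH trans to the nitrile-bearing group) | COc1cc2c(cc1C(C)C)CC[C@@H](C(C)(C)C#N)[C@@]2(O)CO | intermediate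
10 | cyclic thionocarbonate of 9 (spiro 2-thioxo-1,3-dioxolane at C-1, configuration as in 9) | COc1cc2c(cc1C(C)C)CC[C@@H](C(C)(C)C#N)[C@@]23COC(=S)O3 | intermediate
11 | 2-[(2R)-7-methoxy-1-methylidene-6-(propan-2-yl)-1,2,3,4-tetrahydronaphthalen-2-yl]-2-methylpropanenitrile | COc1cc2c(cc1C(C)C)CC[C@@H](C(C)(C)C#N)C2=C | intermediate
12 | N-(diisobutylalumanyl) aldimine of 13 | COc1cc2c(cc1C(C)C)CC[C@@H](C(C)(C)C=N[Al](CC(C)C)CC(C)C)C2=C | intermediate
13 | 2-[(2R)-7-methoxy-1-methylidene-6-(propan-2-yl)-1,2,3,4-tetrahydronaphthalen-2-yl]-2-methylpropanal | COc1cc2c(cc1C(C)C)CC[C@@H](C(C)(C)C=O)C2=C | intermediate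
14 | triphenyl(vinyl)phosphonium bromide | C=C[P+](c1ccccc1)(c1ccccc1)c1ccccc1.[Br-] | starting material
15 | {2-[(1S,2R)-7-methoxy-1-methyl-2-(2-methyl-1-oxopropan-2-yl)-6-(propan-2-yl)-1,2,3,4-tetrahydronaphthalen-1-yl]ethyl}(triphenyl)phosphonium bromide | COc1cc2c(cc1C(C)C)CC[C@@H](C(C)(C)C=O)[C@]2(C)CC[P+](c1ccccc1)(c1ccccc1)c1ccccc1.[Br-] | intermediate
16 | ylide of 15 (triphenylphosphoranylidene at C2) | COc1cc2c(cc1C(C)C)CC[C@@H](C(C)(C)C=O)[C@]2(C)CC=P(c1ccccc1)(c1ccccc1)c1ccccc1 | intermediate
17 | (5S,10S)-12-methoxyabieta-2,8,11,13-tetraene | COc1cc2c(cc1C(C)C)CC[C@H]1C(C)(C)C=CC[C@]21C | intermediate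
18 | (5S,10S)-12-methoxyabieta-8,11,13-triene (ferruginol methyl ether) | COc1cc2c(cc1C(C)C)CC[C@H]1C(C)(C)CCC[C@]21C | intermediate
19 | (5S,10S)-12-methoxyabieta-6,8,11,13-tetraene | COc1cc2c(cc1C(C)C)C=C[C@H]1C(C)(C)CCC[C@]21C | intermediate
20 | (5S,10S)-6α,7α-epoxy-12-methoxyabieta-8,11,13-triene | COc1cc2c(cc1C(C)C)[C@@H]1O[C@@H]1[C@H]1C(C)(C)CCC[C@]21C | intermediate
21 | CNP0327150.1: C2-symmetric dimer of two 12-methoxyabieta-8,11,13-triene units; the 6α-oxygen of each unit is bonded to C7β of the other (central 1,4-dioxane, trans-fused to both rings B); (5S,6R,7R,10S) in each half | COc1cc2c(cc1C(C)C)[C@H]1O[C@H]3[C@H](O[C@@H]1[C@H]1C(C)(C)CCC[C@]21C)c1cc(C(C)C)c(OC)cc1[C@@]1(C)CCCC(C)(C)[C@H]31 | target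

**Step count and risks**
Total step count: 13. Longest linear sequence: 13 steps (from 1).

Steps most likely to fail:

1. Step 9 (Proposed new method). The benzylic radical may be reduced to C10–H, may hand a hydrogen atom back so that the alkene moves into ring B and the C5 configuration erodes, or may add with poor facial selectivity. The fallback sets out from aldehyde 13 and uses cation and metathesis chemistry instead of a radical. Methylenation with Ph3P=CH2 (THF, 0 °C) gives the 1,5-diene F1. Dry HCl (CH2Cl2, −78 °C) adds in the Markovnikov sense to the styrenyl methylene only and gives the tertiary benzylic chloride F2. In the same flask TiCl4 ionises it and allyltrimethylsilane traps the cation anti to the C5 substituent, giving the allyl diene F3. Ring-closing metathesis with the second-generation Grubbs catalyst (CH2Cl2, 40 °C) forms the same C2=C3 bond and comes back to the route at tetraene 17.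

2. Step 13. A 1,2-hydride shift from C6 to the developing C7 cation (Meinwald rearrangement to the 6-ketone) or oligomerisation may outrun the bimolecular C–O bond formation. The fallback sets out from alkene 19 and forms both C7–O bonds by hydride delivery to oxocarbenium ions. Dihydroxylation with OsO4 (cat.)/NMO from the α face gives the cis-diol F4. MnO2 oxidises only the benzylic C7 hydroxyl and gives the α-ketol F5. TMSCl/imidazole gives the silyl ether F6. Et3SiH with catalytic TMSOTf (CH2Cl2, −78 °C) should then effect a twofold reductive etherification, with axial hydride delivery to each C7 oxocarbenium ion (H7 α, O7 β) and C6–O untouched, which comes back to the route at target 21.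

3. Step 5. The tertiary carbanion may attack C5 too slowly next to the fully substituted C10, so that base-induced epoxide isomerisation or alkoxide migration takes over. The fallback sets out from epoxy alcohol 7 and builds the quaternary carbon after the ring opening. Lithiated acetonitrile (THF, −78 → 23 °C), which is unhindered, opens the epoxide at the same carbon and gives the cyanomethyl diol F7. 2,2-Dimethoxypropane with pyridinium p-toluenesulfonate gives the acetonide F8. Two rounds of LiN(iPr)2/MeI give the gem-dimethyl nitrile acetonide F9. Aqueous acetic acid removes the acetonide and comes back to the route at diol 9.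

**Further compounds**
F1 | step 9 | (2S)-7-methoxy-1-methylidene-2-(2-methylbut-3-en-2-yl)-6-(propan-2-yl)-1,2,3,4-tetrahydronaphthalene | COc1cc2c(cc1C(C)C)CC[C@@H](C(C)(C)C=C)C2=C
F2 | step 9 | (2S)-1-chloro-7-methoxy-1-methyl-2-(2-methylbut-3-en-2-yl)-6-(propan-2-yl)-1,2,3,4-tetrahydronaphthalene (both C-1 epimers) | COc1cc2c(cc1C(C)C)CC[C@@H](C(C)(C)C=C)C2(C)Cl
F3 | step 9 | (1S,2S)-7-methoxy-1-methyl-2-(2-methylbut-3-en-2-yl)-1-(prop-2-en-1-yl)-6-(propan-2-yl)-1,2,3,4-tetrahydronaphthalene | COc1cc2c(cc1C(C)C)CC[C@@H](C(C)(C)C=C)[C@]2(C)CC=C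
F4 | step 13 | (5S,10S)-12-methoxyabieta-8,11,13-triene-6α,7α-diol | COc1cc2c(cc1C(C)C)[C@H](O)[C@H](O)[C@H]1C(C)(C)CCC[C@]21C
F5 | step 13 | (5S,10S)-6α-hydroxy-12-methoxyabieta-8,11,13-trien-7-one | COc1cc2c(cc1C(C)C)C(=O)[C@H](O)[C@H]1C(C)(C)CCC[C@]21C
F6 | step 13 | (5S,10S)-12-methoxy-6α-(trimethylsilyloxy)abieta-8,11,13-trien-7-one | COc1cc2c(cc1C(C)C)C(=O)[C@H](O[Si](C)(C)C)[C@H]1C(C)(C)CCC[C@]21C
F7 | step 5 | 2-[(1S,2S)-1-hydroxy-1-(hydroxymethyl)-7-methoxy-6-(propan-2-yl)-1,2,3,4-tetrahydronaphthalen-2-yl]acetonitrile | COc1cc2c(cc1C(C)C)CC[C@@H](CC#N)[C@@]2(O)CO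
F8 | step 5 | acetonide of F7 (spiro 2,2-dimethyl-1,3-dioxolane at C-1) | COc1cc2c(cc1C(C)C)CC[C@@H](CC#N)[C@@]23COC(C)(C)O3
F9 | step 5 | acetonide of 9 (spiro 2,2-dimethyl-1,3-dioxolane at C-1) | COc1cc2c(cc1C(C)C)CC[C@@H](C(C)(C)C#N)[C@@]23COC(C)(C)O3
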